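**Strategy.** The route rests on cutting ring B (C5–C10, labdane numbering) at C7–C8 and C9–C10. This reveals a Diels–Alder reaction between a 2-silyloxy diene built on ring A (C7=C6(OSi)–C5=C10) and a but-2-ynoyl pyrazole (C8≡C9, carrying C17 and C11). In one operation the step closes ring B, creates the quaternary C10 stereocentre under chiral copper control, places the tetrasubstituted C8=C9 alkene with its methyl group and acyl handle, and stores the C6 oxygen as an enol ether. It exploits the pattern of ring B itself: oxygen on C6 para to the carbon-bearing C9, the C8=C9 double bond, and quaternary C10. The acyl group later becomes a vinyl group, which is coupled to a bromobutenolide.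

Key step: step 5

Remark on numbering: labdane numbering is used in the text (ring A C1–C5 and C10; ring B C5–C10; C11 on C9; C17 on C8; C18 and C19 on C4; C20 on C10; side chain C11–C16). Systematic names are in the compound list.

The tert-butyl bis(oxazoline) ligand antipode that delivers the (8aS) adduct 9 is chosen by a test reaction; both antipodes are equally available.

Step 1
Reactants: 1 β-cyclocitral
Product: 2 rac-1-(2,6,6-trimethylcyclohex-1-en-1-yl)ethanol
Conditions: MeMgBr, THF, 0 °C; aq. NH4Cl
Reagents that add atoms: methylmagnesium bromide, C[Mg]Br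
Why: Grignard 1,2-addition to a hindered, non-enolisable enal; the carbinol centre is formed racemic and is erased in step 2.

Step 2
Reactants: 2 rac-1-(2,6,6-trimethylcyclohex-1-en-1-yl)ethanol
Product: 3 1-(2,6,6-trimethylcyclohex-1-en-1-yl)ethanone
Conditions: Dess–Martin periodinane, CH2Cl2, 0 °C → rt
Reagents that add atoms: none
Why: Dess–Martin oxidation of a secondary allylic alcohol under neutral conditions, which leave the tetrasubstituted alkene in place.

Step 3
Reactants: 3 1-(2,6,6-trimethylcyclohex-1-en-1-yl)ethanone
Product: 5 tert-butyldimethylsilyl dienol ether of ketone 3, via lithium dienolate 4 (not isolated)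
Conditions: LiN(iPr)2, THF, −78 °C; TBSOTf, −78 → 0 °C; Et3N, pentane work-up
Reagents that add atoms: tert-butyldimethylsilyl trifluoromethanesulfonate, CC(C)(C)[Si](C)(C)OS(=O)(=O)C(F)(F)F; lithium diisopropylamide, [Li+].CC(C)[N-]C(C)C (its lithium stays only in intermediate 4)
Why: Kinetic deprotonation by the hindered amide occurs at the acetyl methyl group (cross-conjugated enolate, the twisted enone disfavouring γ-deprotonation), and the silyl triflate traps it on oxygen (silyl enol ether formation).

Step 4
Reactants: 6 but-2-ynoic acid; 7 3,5-dimethylpyrazole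
Product: 8 1-(but-2-ynoyl)-3,5-dimethylpyrazole
Conditions: DCC, CH2Cl2, 0 °C → rt
Reagents that add atoms: none
Why: Carbodiimide-mediated N-acylation of the pyrazole through the O-acylisourea, which avoids the acid chloride and its HCl addition to the alkyne.

Step 5
Reactants: 5 tert-butyldimethylsilyl dienol ether; 8 1-(but-2-ynoyl)-3,5-dimethylpyrazole
Product: 9 ring B cyclohexadiene adduct (C6 silyl enol ether, C8=C9 alkene, C11 acyl pyrazole, 10β-methyl)
Conditions: Cu(OTf)2 (10 mol %), tBu-box (11 mol %, antipode giving the (8aS) adduct), 4 Å MS, CH2Cl2, −40 → 0 °C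
Reagents that add atoms: none
Why: Proposed new method: the acyl pyrazole chelates the divalent copper bis(oxazoline) complex through its carbonyl oxygen and N2, which lowers the alkyne LUMO, and the electron-rich diene adds in a concerted but asynchronous [4+2] in which C7–C8 bonding leads and C9–C10 bonding follows; even a stepwise Mukaiyama–Michael limit should collapse to the same ring by attack of the allenoate carbon C9 on the siloxy-stabilised allyl cation at C10. The closest known reactions are divalent-copper-catalysed enantioselective Diels–Alder additions of β-substituted propioloyl pyrazoles to simple dienes and the thermal additions of 1-vinyl-2,6,6-trimethylcyclohexene-type dienes to acetylenic esters; new is their combination on a diene whose reacting terminus is fully substituted. Ring B closes as a six-membered ring by intermolecular [4+2] annulation, suprafacial on both partners, with both ring bonds made in this step. C10 is the only new stereocentre and is set by the catalyst: the C2-symmetric ligand blocks two diagonal quadrants around the bound alkyne, so the bulky trimethylcyclohexene end of the diene must pass through an open quadrant and only one face of C10 can reach C9. The step needs regioselectivity (C7 to the methyl-bearing C8, C10 to the acyl-bearing C9), which the enol ether secures because its β-carbon C7 is the nucleophilic terminus and pairs with the electrophilic β-carbon of the ynoyl unit; it also needs [4+2] over [2+2] periselectivity, which the tertiary allylic character of C10 favours.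

Step 6
Reactants: 9 ring B cyclohexadiene adduct
Product: 11 C11 allylic alcohol with the C6 silyl enol ether intact, via silyloxy dienal 10 (not isolated)
Conditions: iBu2AlH (2.5 equiv), CH2Cl2, −78 → 0 °C; aq. potassium sodium tartrate
Reagents that add atoms: none
Why: N-Acyl pyrazoles are active amides, so the first hydride gives an aminal that loses pyrazole to the aldehyde, which is reduced again (1,2-reduction), while the silyl enol ether and the fully substituted alkene are inert to the aluminium hydride.

Step 7
Reactants: 11 C11 allylic alcohol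
Product: 12 trans-fused 6-oxo-8-en-11-ol (5α-H)
Conditions: Bu4NF, AcOH (1:1.5), THF, −20 → 0 °C
Reagents that add atoms: none
Why: Buffered fluoride cleavage of the silyl enol ether, in which the C5 enolate is protonated under kinetic control from the α-face, anti to the axial C20 methyl and the 4β-methyl group, giving the trans ring fusion; as with Birch-type dienol ethers, the β,γ-unsaturated ketone should be released without conjugation.

Step 8
Reactants: 12 trans-fused 6-oxo-8-en-11-ol
Product: 13 6β,11-diol
Conditions: LiAlH4, Et2O, −78 → 0 °C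
Reagents that add atoms: none
Why: Hydride reduction of the ketone from the α-face, because the β-face of C6 is screened by the 1,3-related axial methyl groups on C10 and C4, which gives the axial 6β-alcohol (6R) as is usual for 6-oxo labdanes and drimanes.

Step 9
Reactants: 13 6β,11-diol
Product: 14 6β-hydroxy-8-en-11-al
Conditions: MnO2 (activated, excess), CH2Cl2, rt
Reagents that add atoms: none
Why: MnO2 oxidises only allylic alcohols, so the primary C11 carbinol becomes the enal while the hindered homoallylic 6β-hydroxyl is left untouched (chemoselective allylic oxidation).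

Step 10
Reactants: 14 6β-hydroxy-8-en-11-al
Product: 15 9-vinyl-8-en-6β-ol
Conditions: Ph3PCH3Br, KOtBu, THF, 0 °C; then 14, 0 °C → rt
Reagents that add atoms: methyltriphenylphosphonium bromide, C[P+](c1ccccc1)(c1ccccc1)c1ccccc1.[Br-]
Why: Wittig methylenation of a β-cyclocitral-type enal, run on the free alcohol with excess ylide because a C6 alkoxide is too poor a leaving group for vinylogous elimination.

Step 11
Reactants: 15 9-vinyl-8-en-6β-ol
Product: 16 6β-acetoxy-9-vinyl-8-ene
Conditions: Ac2O, DMAP, Et3N, CH2Cl2, rt → 40 °C
Reagents that add atoms: acetic anhydride, CC(=O)OC(C)=O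
Why: DMAP-catalysed acetylation of the hindered axial alcohol, which proceeds at oxygen with retention at C6.

Step 12
Reactants: 16 6β-acetoxy-9-vinyl-8-ene; 17 4-bromofuran-2(5H)-one
Product: 19 target 6β-acetoxylabda-8,13-dien-15,16-olide, via alkylborane 18 (not isolated)
Conditions: 9-BBN-H, THF, 0 °C → rt; then 17, Pd(dppf)Cl2 (5 mol %), AsPh3, aq. K3PO4, DMF, rt → 50 °C
Reagents that add atoms: 9-borabicyclo[3.3.1]nonane, B1C2CCCC1CCC2 (its boron group stays only in intermediate 18)
Why: Anti-Markovnikov hydroboration of the only monosubstituted alkene gives the primary C12 borane, which undergoes B-alkyl Suzuki–Miyaura coupling with the vinylogous acyl bromide 17, forming C12–C13 without touching the acetate or the tetrasubstituted alkene and creating no stereocentre.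

**Compound list**

1 | β-cyclocitral (2,6,6-trimethylcyclohex-1-ene-1-carbaldehyde) | CC1=C(C=O)C(C)(C)CCC1 | starting material
2 | rac-1-(2,6,6-trimethylcyclohex-1-en-1-yl)ethanol | CC(O)C1=C(C)CCCC1(C)C | intermediate
3 | 1-(2,6,6-trimethylcyclohex-1-en-1-yl)ethanone | CC(=O)C1=C(C)CCCC1(C)C | intermediate
4 | lithium 1-(2,6,6-trimethylcyclohex-1-en-1-yl)ethen-1-olate (not isolated) | [Li+].[O-]C(=C)C1=C(C)CCCC1(C)C | intermediate
5 | tert-butyldimethyl{[1-(2,6,6-trimethylcyclohex-1-en-1-yl)ethenyl]oxy}silane | C=C(O[Si](C)(C)C(C)(C)C)C1=C(C)CCCC1(C)C | intermediate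
6 | but-2-ynoic acid | CC#CC(=O)O | starting material
7 | 3,5-dimethylpyrazole | Cc1cc(C)n[nH]1 | starting material
8 | 1-(but-2-ynoyl)-3,5-dimethylpyrazole | CC#CC(=O)n1nc(C)cc1C | intermediate
9 | [(8aS)-4-(tert-butyldimethylsilyloxy)-2,5,5,8a-tetramethyl-3,5,6,7,8,8a-hexahydronaphthalen-1-yl](3,5-dimethylpyrazol-1-yl)methanone | CC1=C(C(=O)n2nc(C)cc2C)[C@@]2(C)CCCC(C)(C)C2=C(O[Si](C)(C)C(C)(C)C)C1 | intermediate
10 | (8aS)-4-(tert-butyldimethylsilyloxy)-2,5,5,8a-tetramethyl-3,5,6,7,8,8a-hexahydronaphthalene-1-carbaldehyde (not isolated) | CC1=C(C=O)[C@@]2(C)CCCC(C)(C)C2=C(O[Si](C)(C)C(C)(C)C)C1 | intermediate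
11 | [(8aR)-4-(tert-butyldimethylsilyloxy)-2,5,5,8a-tetramethyl-3,5,6,7,8,8a-hexahydronaphthalen-1-yl]methanol (same spatial arrangement as 9; the descriptor changes only through CIP ranking) | CC1=C(CO)[C@@]2(C)CCCC(C)(C)C2=C(O[Si](C)(C)C(C)(C)C)C1 | intermediate
12 | (4aS,8aS)-4-(hydroxymethyl)-3,4a,8,8-tetramethyl-4a,5,6,7,8,8a-hexahydronaphthalen-1(2H)-one | O=C1CC(C)=C(CO)[C@@]2(C)CCCC(C)(C)[C@H]12 | intermediate
13 | (1R,4aS,8aS)-4-(hydroxymethyl)-3,4a,8,8-tetramethyl-1,2,4a,5,6,7,8,8a-octahydronaphthalen-1-ol | O[C@@H]1CC(C)=C(CO)[C@@]2(C)CCCC(C)(C)[C@H]12 | intermediate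
14 | (4R,4aS,8aS)-4-hydroxy-2,5,5,8a-tetramethyl-3,4,4a,5,6,7,8,8a-octahydronaphthalene-1-carbaldehyde | O[C@@H]1CC(C)=C(C=O)[C@@]2(C)CCCC(C)(C)[C@H]12 | intermediate
15 | (1R,4aS,8aS)-4-ethenyl-3,4a,8,8-tetramethyl-1,2,4a,5,6,7,8,8a-octahydronaphthalen-1-ol | O[C@@H]1CC(C)=C(C=C)[C@@]2(C)CCCC(C)(C)[C@H]12 | intermediate
16 | (1R,4aS,8aS)-4-ethenyl-3,4a,8,8-tetramethyl-1,2,4a,5,6,7,8,8a-octahydronaphthalen-1-yl acetate | CC(=O)O[C@@H]1CC(C)=C(C=C)[C@@]2(C)CCCC(C)(C)[C@H]12 | intermediate
17 | 4-bromofuran-2(5H)-one | BrC1=CC(=O)OC1 | starting material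
18 | (1R,4aS,8aS)-4-[2-(9-borabicyclo[3.3.1]nonan-9-yl)ethyl]-3,4a,8,8-tetramethyl-1,2,4a,5,6,7,8,8a-octahydronaphthalen-1-yl acetate (not isolated) | CC(=O)O[C@@H]1CC(C)=C(CCB2C3CCCC2CCC3)[C@@]2(C)CCCC(C)(C)[C@H]12 | intermediate
19 | (1R,4aS,8aS)-3,4a,8,8-tetramethyl-4-[2-(5-oxo-2,5-dihydrofuran-3-yl)ethyl]-1,2,4a,5,6,7,8,8a-octahydronaphthalen-1-yl acetate (5S,6R,10S in labdane numbering) | CC(=O)O[C@@H]1CC(C)=C(CCC2=CC(=O)OC2)[C@@]2(C)CCCC(C)(C)[C@H]12 | target

**Totals.** Total step count: 12. Longest linear sequence: 11 steps (steps 1–3 and 5–12; step 4 is the one-step dienophile branch).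

**Steps most likely to fail**

1. Step 5 (the proposed method). The hindered diene may fail to reach the s-cis geometry inside the chiral pocket. The reaction may divert to a stepwise Mukaiyama–Michael or [2+2] course, the Lewis acid may strip the silyl group, or enantiofacial selectivity may be poor. The fallback uses known chemistry and sets out from 5 and 8. They are heated without catalyst (toluene, sealed tube, 110–130 °C, or under high pressure), the established thermal mode for 1-vinyl-2,6,6-trimethylcyclohexene-type dienes with acetylenic carbonyl compounds. This should give the racemic adduct F1 with the same polarity-controlled regiochemistry. Preparative chromatography on a chiral stationary phase then separates F1 into 9 and its (8aR)-enantiomer F2, which is set aside. The route is rejoined at 9.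

2. Step 7. Protonation at C5 may occur from the β-face (cis ring fusion), or the C8=C9 double bond may migrate into conjugation with the new ketone. The fallback sets out from 9 and unveils the ketone before the acyl group is touched. Hydrolysis of the enol ether on 9 itself (1 M HCl, THF, rt) takes place while C8=C9 is held in conjugation with the acyl pyrazole, and C5 can equilibrate through its enol to the trans-fused keto acyl pyrazole F3. LiAlH4 (Et2O, −78 → 0 °C) then reduces the ketone from the α-face and the acyl pyrazole to the primary carbinol in one operation. The route is rejoined at diol 13.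

3. Step 12. Hydroboration of the doubly flanked vinyl group may be sluggish, or protodeboronation and base-induced breakdown of the bromobutenolide may outrun transmetalation. The fallback sets out from diol 13 and builds the side chain by allylic sp3–sp3 coupling and furan oxidation.
   - Appel bromination (CBr4, PPh3, CH2Cl2, −20 °C) converts only the primary allylic hydroxyl and should give allylic bromide F4.
   - Li2CuCl4-catalysed coupling (THF, −78 → 0 °C) with excess furan-3-ylmethylmagnesium chloride F5, made from commercial 3-(chloromethyl)furan and Mg in THF, joins C11 to C12 and gives furan alcohol F6. This coupling is known for β-cyclogeranyl-type bromides.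
   - Acetylation (Ac2O, DMAP, Et3N) gives furan acetate F7.
   - Photooxygenation (O2, hν, rose bengal, iPr2NEt, CH2Cl2, −78 °C) adds singlet oxygen across the furan, which should be much faster at this temperature than the ene reaction of the hindered tetrasubstituted alkene. The hindered amine removes the less hindered C15–H of the endoperoxide (Kornblum–DeLaMare fragmentation), giving γ-hydroxybutenolide F8 with the carbonyl on C15.
   - NaBH4 (EtOH, 0 °C) reduces the masked aldehyde at C16, and relactonisation returns to target 19.

**Further compounds**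

F1 | step 5 | rac-[4-(tert-butyldimethylsilyloxy)-2,5,5,8a-tetramethyl-3,5,6,7,8,8a-hexahydronaphthalen-1-yl](3,5-dimethylpyrazol-1-yl)methanone | CC1=C(C(=O)n2nc(C)cc2C)C2(C)CCCC(C)(C)C2=C(O[Si](C)(C)C(C)(C)C)C1
F2 | step 5 | (8aR)-enantiomer of adduct 9 | CC1=C(C(=O)n2nc(C)cc2C)[C@]2(C)CCCC(C)(C)C2=C(O[Si](C)(C)C(C)(C)C)C1
F3 | step 7 | (4aS,8aS)-4-(3,5-dimethylpyrazole-1-carbonyl)-3,4a,8,8-tetramethyl-4a,5,6,7,8,8a-hexahydronaphthalen-1(2H)-one | O=C1CC(C)=C(C(=O)n3nc(C)cc3C)[C@@]2(C)CCCC(C)(C)[C@H]12
F4 | step 12 | (1R,4aS,8aS)-4-(bromomethyl)-3,4a,8,8-tetramethyl-1,2,4a,5,6,7,8,8a-octahydronaphthalen-1-ol | O[C@@H]1CC(C)=C(CBr)[C@@]2(C)CCCC(C)(C)[C@H]12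
F5 | step 12 | furan-3-ylmethylmagnesium chloride | Cl[Mg]Cc1ccoc1
F6 | step 12 | (1R,4aS,8aS)-4-[2-(furan-3-yl)ethyl]-3,4a,8,8-tetramethyl-1,2,4a,5,6,7,8,8a-octahydronaphthalen-1-ol | O[C@@H]1CC(C)=C(CCc2ccoc2)[C@@]2(C)CCCC(C)(C)[C@H]12
F7 | step 12 | (1R,4aS,8aS)-4-[2-(furan-3-yl)ethyl]-3,4a,8,8-tetramethyl-1,2,4a,5,6,7,8,8a-octahydronaphthalen-1-yl acetate | CC(=O)O[C@@H]1CC(C)=C(CCc2ccoc2)[C@@]2(C)CCCC(C)(C)[C@H]12
F8 | step 12 | (1R,4aS,8aS)-4-[2-(2-hydroxy-5-oxo-2,5-dihydrofuran-3-yl)ethyl]-3,4a,8,8-tetramethyl-1,2,4a,5,6,7,8,8a-octahydronaphthalen-1-yl acetate (both epimers at the lactol carbon) | CC(=O)O[C@@H]1CC(C)=C(CCC2=CC(=O)OC2O)[C@@]2(C)CCCC(C)(C)[C@H]12
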